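**Retrosynthetic overview**
- The pyranone ring is the only ring built and is formed last. Opening O1–C2 and saturating C2–C3 of the flavone leads back to an (E)-2'-hydroxychalcone (forward: I2/DMSO oxidative cyclisation).
- Key C–C bond (flavone C2–C3): intermolecular Claisen–Schmidt aldol condensation of 2'-hydroxy-4',5',6'-trimethoxyacetophenone with 3,4,5-trimethoxybenzaldehyde.
- The acetophenone comes from C-acetylation of the symmetric 3,4,5-trimethoxyphenol, where only one regioisomer is possible.
- Both benzene rings are bought with all six methoxy groups in place, so no O-methylation or protecting group is needed.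

Assumption: the target SMILES has no stereocentre and no stereogenic double bond (an achiral, planar flavone). "Single enantiomer" therefore means this one achiral compound, and no asymmetric step is required.

**Step 1**
Reactants: 1 3,4,5-trimethoxyphenol
Product: 3 1-(6-hydroxy-2,3,4-trimethoxyphenyl)ethan-1-one, via BF2 chelate 2 (not isolated)
Conditions: AcOH, BF3·OEt2 (3 equiv), 85 °C, 3 h; then ice-water, brief reflux in aq. EtOH
Reagents that add atoms: acetic acid, CC(=O)O
Why: In this BF3-promoted Friedel–Crafts (Fries-type) C-acetylation the two free ring positions of 1 are equivalent and each is activated ortho/para by three oxygen donors, so only one regioisomer can form, it is held as the deactivated chelate 2 (which blocks a second acylation) until water releases 3, and no stereocentre is created.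

**Step 2**
Reactants: 3 1-(6-hydroxy-2,3,4-trimethoxyphenyl)ethan-1-one; 4 3,4,5-trimethoxybenzaldehyde (1.1 equiv)
Product: 6 (E)-1-(6-hydroxy-2,3,4-trimethoxyphenyl)-3-(3,4,5-trimethoxyphenyl)prop-2-en-1-one, via racemic aldol adduct 5 (not isolated)
Conditions: KOH (50% aq., 10 equiv), EtOH, 0 °C to rt, 48 h; then 2 M HCl to pH 3
Reagents that add atoms: none
Why: In this Claisen–Schmidt crossed aldol condensation 4 cannot enolise and 3 is the only enolate source, so the enolate adds intermolecularly to the aldehyde to make the key C–C bond, and E1cB dehydration of 5 erases its stereocentre and gives the thermodynamically favoured E-enone.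

**Step 3**
Reactants: 6 (E)-1-(6-hydroxy-2,3,4-trimethoxyphenyl)-3-(3,4,5-trimethoxyphenyl)prop-2-en-1-one
Product: 8 5,6,7-trimethoxy-2-(3,4,5-trimethoxyphenyl)-4H-chromen-4-one, via racemic flavanone 7 (not isolated)
Conditions: I2 (10 mol %), DMSO, 130 °C, 3 h; pour into ice-water, filter, recrystallise from MeOH
Reagents that add atoms: none
Why: In this iodine-catalysed oxidative cyclisation the 2'-phenol closes the ring by 6-endo oxa-Michael addition to give 7, iodine then dehydrogenates C2–C3 with DMSO as terminal oxidant, and the transient C2 stereocentre is destroyed on forming the aromatic 4-pyranone, so any chalcone/flavanone mixture carried over from step 2 converges on the achiral target.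

**Compound list**
1 | 3,4,5-trimethoxyphenol | COc1cc(O)cc(OC)c1OC | starting material
2 | BF2 chelate of 3 (six-membered O–BF2–O ring spanning the phenolate O and the ketone O; formed in the flask, not isolated) | CC1=[O+][B-](F)(F)Oc2cc(OC)c(OC)c(OC)c21 | intermediate
3 | 1-(6-hydroxy-2,3,4-trimethoxyphenyl)ethan-1-one (2'-hydroxy-4',5',6'-trimethoxyacetophenone) | CC(=O)c1c(O)cc(OC)c(OC)c1OC | intermediate
4 | 3,4,5-trimethoxybenzaldehyde | COc1cc(C=O)cc(OC)c1OC | starting material
5 | rac-3-hydroxy-1-(6-hydroxy-2,3,4-trimethoxyphenyl)-3-(3,4,5-trimethoxyphenyl)propan-1-one (aldol adduct; racemic, not isolated) | COc1cc(C(O)CC(=O)c2c(O)cc(OC)c(OC)c2OC)cc(OC)c1OC | intermediate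
6 | (E)-1-(6-hydroxy-2,3,4-trimethoxyphenyl)-3-(3,4,5-trimethoxyphenyl)prop-2-en-1-one (2'-hydroxy-3,4,4',5,5',6'-hexamethoxychalcone) | COc1cc(/C=C/C(=O)c2c(O)cc(OC)c(OC)c2OC)cc(OC)c1OC | intermediate
7 | rac-5,6,7-trimethoxy-2-(3,4,5-trimethoxyphenyl)chroman-4-one (flavanone; racemic, not isolated) | COc1cc(C2CC(=O)c3c(OC)c(OC)c(OC)cc3O2)cc(OC)c1OC | intermediate
8 | 5,6,7-trimethoxy-2-(3,4,5-trimethoxyphenyl)-4H-chromen-4-one (5,6,7,3',4',5'-hexamethoxyflavone; achiral) | COc1cc(-c2cc(=O)c3c(OC)c(OC)c(OC)cc3o2)cc(OC)c1OC | target

**Total step count:** 3
**Longest linear sequence:** 3 (1 → 3 → 6 → 8; 4 enters at step 2)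

**Steps most likely to fail** (ranked: step 3 most likely, then step 1, then step 2; discussed in route order)

Step 1. The risks are cleavage of the methoxy group ortho to the new ketone by hot BF3, and a chelate 2 that is slow to hydrolyse. The fallback sets out from 1 and comes back to the route at 3. It replaces the boron-promoted acylation by a Houben–Hoesch reaction. Compound 1, acetonitrile and ZnCl2 in dry Et2O are saturated with HCl gas at 0 °C. The phloroglucinol-type ring attacks the nitrilium ion at the only free position type, and 1-(6-hydroxy-2,3,4-trimethoxyphenyl)ethan-1-iminium chloride F1 precipitates. The salt is filtered off and boiled in water, which hydrolyses it to 3. No hot oxophilic Lewis acid is involved, so neither ether cleavage nor boron chelation can occur.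

Step 2. The risks are a sluggish reaction between an electron-rich, hindered ketone and an electron-rich aldehyde, Cannizzaro loss of 4, and a chalcone/flavanone mixture that is hard to crystallise. The fallback sets out from 3 and comes back to the route at 8, so it also bypasses step 3. It uses an intermolecular Claisen-type C-aroylation at the correct oxidation level. Compound 3 is treated with LiHMDS (4 equiv, THF, −78 °C) and then with commercial 3,4,5-trimethoxybenzoyl chloride (COc1cc(C(=O)Cl)cc(OC)c1OC). Quenching with dilute HCl gives 1-(6-hydroxy-2,3,4-trimethoxyphenyl)-3-(3,4,5-trimethoxyphenyl)propane-1,3-dione F2. Catalytic H2SO4 in AcOH at 100 °C then cyclodehydrates it to 8.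

Step 3. The risks are iodination of the electron-rich C8 position and partial loss of the 5-O-methyl group to HI at 130 °C. The fallback sets out from 6 and comes back to the route at 8. It separates ring closure from oxidation and uses no iodine. Compound 6 is cyclised with NaOAc in refluxing EtOH, and the flavanone 7 is isolated this time; the 6'-methoxy group favours the closed form. Compound 7 is then dehydrogenated by hydride abstraction with DDQ in refluxing dioxane to give 8. This fallback makes no compound outside the compound list (F0).

**Further compounds**
F1 | step 1 | 1-(6-hydroxy-2,3,4-trimethoxyphenyl)ethan-1-iminium chloride | CC(=[NH2+])c1c(O)cc(OC)c(OC)c1OC.[Cl-]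
F2 | step 2 | 1-(6-hydroxy-2,3,4-trimethoxyphenyl)-3-(3,4,5-trimethoxyphenyl)propane-1,3-dione | COc1cc(C(=O)CC(=O)c2c(O)cc(OC)c(OC)c2OC)cc(OC)c1OC
F0 | step 3 | none | none
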